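**Strategy.** Everything rests on disconnecting the C4–C5 bond of the nonenoic acid chain (C1 = carboxyl carbon). C5 is a tertiary C–H stereocentre that sits on ring carbon 3 of the furan and next to the C4 methylene, so it can be generated as an oxygen-bearing, furan-stabilised carbanion. In one operation this lithiated carbamate captures a primary boronic ester carrying C1–C4 and the chain-C3 methyl stereocentre, and a stereospecific 1,2-shift of C4 from boron to C5 joins the two halves and sets C5 as a tertiary boronic ester. The precursor is the (R)-N,N-diisopropylcarbamate of the prenylated (5-arylfuran-3-yl)carbinol, both phenols masked as silyl ethers.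

Key step: step 11

Remarks on the chemistry (assumptions):
- The target is (3R,5S). Carbamate 10 is R, boronic ester 17 is R and tertiary boronic ester 20 is 3R,5S; these were rechecked against the target and are consistent.
- The sense of induction in step 3 is taken from aryl aldehydes ((R)-TRIP gives the (R)-carbinol) and that in step 6 from 3-substituted glutaric anhydrides ((DHQD)2AQN is taken to give the (S)-half-ester). Should either sense prove opposite, the mirror-image catalyst ((S)-TRIP or (DHQ)2AQN) is used and nothing else changes.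
- Compounds 1, 3, 5, 8 and 11 are taken as purchasable.

**Fragment A: carbamate 10**

Step 1
Reactants: 1 2-bromobenzene-1,4-diol (bromohydroquinone)
Product: 2 2-bromo-1,4-bis(tert-butyldimethylsilyloxy)benzene
Conditions: TBSCl (2.4 equiv), imidazole (5 equiv), DMF, 0 °C to rt
Reagents that add atoms: tert-butyldimethylsilyl chloride, CC(C)(C)[Si](C)(C)Cl
Why: Silyl ether formation on both phenols is routine for hydroquinones and gives ethers that tolerate palladium catalysis, metathesis and alkyllithium at low temperature while being poor directors of ring metalation.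

Step 2
Reactants: 2 2-bromo-1,4-bis(tert-butyldimethylsilyloxy)benzene; 3 (4-formylfuran-2-yl)boronic acid (1.5 equiv)
Product: 4 5-[2,5-bis(tert-butyldimethylsilyloxy)phenyl]furan-3-carbaldehyde
Conditions: Pd(OAc)2 (2 mol %), SPhos (4 mol %), K3PO4 (2 equiv), THF/H2O, 40 °C
Reagents that add atoms: none
Why: A Suzuki–Miyaura coupling with a dialkylbiarylphosphine ligand should join the hindered, electron-rich aryl bromide to furan C2 at a temperature low enough that the furylboronic acid is not lost to protodeboronation and the aryl silyl ethers and the aldehyde survive the phosphate base.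

Step 3
Reactants: 4 5-[2,5-bis(tert-butyldimethylsilyloxy)phenyl]furan-3-carbaldehyde; 5 allylboronic acid pinacol ester (1.2 equiv)
Product: 7 (R)-1-{5-[2,5-bis(tert-butyldimethylsilyloxy)phenyl]furan-3-yl}but-3-en-1-ol, via O-pinacolboryl ether 6 (not isolated)
Conditions: (R)-TRIP (5 mol %), toluene, −30 °C; aq. NH4Cl work-up
Reagents that add atoms: none
Why: In this chiral phosphoric acid-catalysed allylboration the acid binds the boronate oxygen and the chair-like six-membered transition state inside the catalyst pocket delivers allyl to one aldehyde face, which should set the (R)-carbinol as with aryl aldehydes, and the O–B bond is hydrolysed on work-up.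

Step 4
Reactants: 7 (R)-1-{5-[2,5-bis(tert-butyldimethylsilyloxy)phenyl]furan-3-yl}but-3-en-1-ol; 8 2-methyl-2-butene (large excess)
Product: 9 (R)-1-{5-[2,5-bis(tert-butyldimethylsilyloxy)phenyl]furan-3-yl}-4-methylpent-3-en-1-ol
Conditions: second-generation Grubbs catalyst RuCl2(=CHPh)(H2IMes)(PCy3) (5 mol %), CH2Cl2/2-methyl-2-butene, 40 °C, sealed vessel
Reagents that add atoms: none
Why: Olefin cross-metathesis of the terminal alkene with excess 2-methyl-2-butene exchanges =CH2 for =CMe2 to give the prenyl group, the trisubstituted product and the furan being inert to further metathesis and the carbinol centre not being touched.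

Step 5
Reactants: 9 (R)-1-{5-[2,5-bis(tert-butyldimethylsilyloxy)phenyl]furan-3-yl}-4-methylpent-3-en-1-ol
Product: 10 (R)-1-{5-[2,5-bis(tert-butyldimethylsilyloxy)phenyl]furan-3-yl}-4-methylpent-3-en-1-yl N,N-diisopropylcarbamate
Conditions: iPr2NCOCl (1.5 equiv), Et3N (2 equiv), DMAP (0.1 equiv), toluene, 80 °C
Reagents that add atoms: N,N-diisopropylcarbamoyl chloride, CC(C)N(C(C)C)C(=O)Cl
Why: O-Carbamoylation (acyl substitution at the carbamoyl chloride) breaks no bond to the stereocentre and installs the group that both directs the lithiation and leaves in the key step; amine base is used so that no alkoxide can strip the aryl silyl ethers.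

**Fragment B: boronic ester 17**

Step 6
Reactants: 11 3-methylglutaric anhydride
Product: 12 (S)-5-methoxy-3-methyl-5-oxopentanoic acid
Conditions: (DHQD)2AQN (15 mol %), MeOH (10 equiv), Et2O, −40 °C
Reagents that add atoms: methanol, CO
Why: In this cinchona-alkaloid-catalysed desymmetrising alcoholysis the quinuclidine acts as a chiral general base that directs methanol to one of the two enantiotopic carbonyl groups, which creates the chain-C3 methyl stereocentre.

Step 7
Reactants: 12 (S)-5-methoxy-3-methyl-5-oxopentanoic acid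
Product: 13 1-tert-butyl 5-methyl (R)-3-methylpentanedioate
Conditions: tert-butyl 2,2,2-trichloroacetimidate (2 equiv), BF3·OEt2 (cat.), cyclohexane/CH2Cl2, rt
Reagents that add atoms: tert-butyl 2,2,2-trichloroacetimidate, CC(C)(C)OC(=N)C(Cl)(Cl)Cl
Why: Acid-catalysed O-tert-butylation of the free acid by the imidate runs under nearly neutral conditions that leave the methyl ester and the stereocentre alone (the descriptor changes only because the priorities change).

Step 8
Reactants: 13 1-tert-butyl 5-methyl (R)-3-methylpentanedioate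
Product: 14 (R)-5-tert-butoxy-3-methyl-5-oxopentanoic acid
Conditions: LiOH·H2O (1.2 equiv), THF/H2O, 0 °C; then 1 M HCl to pH 3
Reagents that add atoms: lithium hydroxide, [Li+].[OH-]
Why: Saponification (acyl–oxygen cleavage by hydroxide) is selective for the unhindered methyl ester over the tert-butyl ester, and the stereocentre, being β to both carbonyls, cannot epimerise, so the two chain ends have simply exchanged roles.

Step 9
Reactants: 14 (R)-5-tert-butoxy-3-methyl-5-oxopentanoic acid
Product: 15 1-tert-butyl 5-(1,3-dioxoisoindolin-2-yl) (S)-3-methylpentanedioate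
Conditions: N-hydroxyphthalimide (1.1 equiv), DIC (1.1 equiv), DMAP (5 mol %), CH2Cl2, rt
Reagents that add atoms: N-hydroxyphthalimide, ON1C(=O)c2ccccc2C1=O
Why: A carbodiimide-mediated (Steglich-type) esterification converts the primary carboxylic acid into its redox-active N-acyloxyphthalimide without touching the stereocentre (descriptor change by priority only).

Step 10
Reactants: 15 1-tert-butyl 5-(1,3-dioxoisoindolin-2-yl) (S)-3-methylpentanedioate
Product: 17 tert-butyl (R)-3-methyl-4-(4,4,5,5-tetramethyl-1,3,2-dioxaborolan-2-yl)butanoate, via catechol boronic ester 16 (not isolated)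
Conditions: bis(catecholato)diboron (1.25 equiv), DMAc, blue LEDs, rt; then pinacol (4 equiv), Et3N, rt
Reagents that add atoms: bis(catecholato)diboron, B1(B2Oc3ccccc3O2)Oc2ccccc2O1; pinacol, CC(C)(O)C(C)(C)O
Why: In this photoinduced decarboxylative borylation the N-acyloxyphthalimide fragments to CO2 and the primary C4 radical, which is borylated by the diboron–amide complex, and diol exchange gives the stable pinacol ester; the radical is one carbon away from C3, so that centre is unaffected.

**Union and endgame**

Step 11
Reactants: 10 (R)-1-{5-[2,5-bis(tert-butyldimethylsilyloxy)phenyl]furan-3-yl}-4-methylpent-3-en-1-yl N,N-diisopropylcarbamate (1.0 equiv); 17 tert-butyl (R)-3-methyl-4-(4,4,5,5-tetramethyl-1,3,2-dioxaborolan-2-yl)butanoate (1.2 equiv)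
Product: 20 tert-butyl (3R,5S)-5-{5-[2,5-bis(tert-butyldimethylsilyloxy)phenyl]furan-3-yl}-3,8-dimethyl-5-(4,4,5,5-tetramethyl-1,3,2-dioxaborolan-2-yl)non-7-enoate, via lithiated carbamate 18 (not isolated), via lithium boronate complex 19 (not isolated)
Conditions: sBuLi (1.05 equiv), Et2O, −78 °C, 1 h; 17 in Et2O, −78 °C, 2 h; MgBr2·OEt2 in MeOH, −78 °C to rt, 16 h
Reagents that add atoms: none
Why: sBuLi, pre-coordinated to the carbamate carbonyl, removes the furylic C5–H with retention to give a chelated organolithium that is configurationally stable in Et2O at −78 °C, and boronic ester 17 captures it with retention to form boronate 19; on warming, C4 migrates from boron to C5 antiperiplanar to the departing carbamate with inversion at C5. This is a lithiation–borylation, that is a stereospecific 1,2-metallate rearrangement of the type established for enantioenriched secondary benzylic carbamates with pinacol boronic esters, the furan-3-yl ring taking the part of the aryl group. No ring is closed. The new C5 stereocentre is controlled solely by the carbinol configuration of 10 (retention, retention, inversion leads to 5S as drawn), and C3 is a spectator. The step needs site selectivity for the furylic C–H over furan C2–H and the silylated arene, which the complex-induced proximity effect of the carbamate and the absence of a diamine should secure, and chemoselectivity for boron over the tert-butyl ester, which the much faster boronate formation and the bulk of the ester should secure. MgBr2/MeOH added before warming speeds the shift and protonates any organolithium released by reversal, so that the stereospecificity is not eroded.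

Step 12
Reactants: 20 tert-butyl (3R,5S)-5-{5-[2,5-bis(tert-butyldimethylsilyloxy)phenyl]furan-3-yl}-3,8-dimethyl-5-(4,4,5,5-tetramethyl-1,3,2-dioxaborolan-2-yl)non-7-enoate
Product: 21 tert-butyl (3R,5S)-5-[5-(2,5-dihydroxyphenyl)furan-3-yl]-3,8-dimethylnon-7-enoate
Conditions: Bu4NF·3H2O (5 equiv), n-pentane/toluene, 45 °C, argon; aq. NH4Cl work-up
Reagents that add atoms: none
Why: In this fluoride-mediated protodeboronation of a tertiary heterobenzylic boronic ester, fluoride adds to boron and the C–B bond is protonated by boron-bound water on the same face (retention), which turns C5–B into C5–H with the 5S configuration, while the same reagent cleaves both aryl silyl ethers and leaves the tert-butyl ester.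

Step 13
Reactants: 21 tert-butyl (3R,5S)-5-[5-(2,5-dihydroxyphenyl)furan-3-yl]-3,8-dimethylnon-7-enoate
Product: 23 (3R,5S)-5-[5-(2,5-dihydroxyphenyl)furan-3-yl]-3,8-dimethylnon-7-enoic acid, via tris(trimethylsilyl) derivative 22 (not isolated)
Conditions: TMSOTf (5 equiv), 2,6-lutidine (7 equiv), CH2Cl2, 0 °C to rt, argon; then aq. citric acid/MeOH
Reagents that add atoms: none
Why: In this silyl triflate-mediated tert-butyl ester cleavage, O-silylation of the ester expels isobutene without any protic acid, so the furan, the prenyl alkene, the hydroquinone and both stereocentres are left alone, and the transient trimethylsilyl ester and ethers hydrolyse on work-up.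

**Compound list**

1 | 2-bromobenzene-1,4-diol | Oc1ccc(O)c(Br)c1 | starting material
2 | 2-bromo-1,4-bis(tert-butyldimethylsilyloxy)benzene | CC(C)(C)[Si](C)(C)Oc1ccc(O[Si](C)(C)C(C)(C)C)c(Br)c1 | intermediate
3 | (4-formylfuran-2-yl)boronic acid | OB(O)c1cc(C=O)co1 | starting material
4 | 5-[2,5-bis(tert-butyldimethylsilyloxy)phenyl]furan-3-carbaldehyde | O=Cc1coc(-c2cc(O[Si](C)(C)C(C)(C)C)ccc2O[Si](C)(C)C(C)(C)C)c1 | intermediate
5 | allylboronic acid pinacol ester | C=CCB1OC(C)(C)C(C)(C)O1 | starting material
6 | 2-{[(1R)-1-{5-[2,5-bis(tert-butyldimethylsilyloxy)phenyl]furan-3-yl}but-3-en-1-yl]oxy}-4,4,5,5-tetramethyl-1,3,2-dioxaborolane | CC1(C)OB(O[C@H](CC=C)c2coc(-c3cc(O[Si](C)(C)C(C)(C)C)ccc3O[Si](C)(C)C(C)(C)C)c2)OC1(C)C | intermediate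
7 | (R)-1-{5-[2,5-bis(tert-butyldimethylsilyloxy)phenyl]furan-3-yl}but-3-en-1-ol | O[C@H](CC=C)c1coc(-c2cc(O[Si](C)(C)C(C)(C)C)ccc2O[Si](C)(C)C(C)(C)C)c1 | intermediate
8 | 2-methyl-2-butene | CC=C(C)C | starting material
9 | (R)-1-{5-[2,5-bis(tert-butyldimethylsilyloxy)phenyl]furan-3-yl}-4-methylpent-3-en-1-ol | O[C@H](CC=C(C)C)c1coc(-c2cc(O[Si](C)(C)C(C)(C)C)ccc2O[Si](C)(C)C(C)(C)C)c1 | intermediate
10 | (R)-1-{5-[2,5-bis(tert-butyldimethylsilyloxy)phenyl]furan-3-yl}-4-methylpent-3-en-1-yl N,N-diisopropylcarbamate | CC(C)N(C(C)C)C(=O)O[C@H](CC=C(C)C)c1coc(-c2cc(O[Si](C)(C)C(C)(C)C)ccc2O[Si](C)(C)C(C)(C)C)c1 | intermediate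
11 | 3-methylglutaric anhydride | CC1CC(=O)OC(=O)C1 | starting material
12 | (S)-5-methoxy-3-methyl-5-oxopentanoic acid | COC(=O)C[C@@H](C)CC(=O)O | intermediate
13 | 1-tert-butyl 5-methyl (R)-3-methylpentanedioate | COC(=O)C[C@@H](C)CC(=O)OC(C)(C)C | intermediate
14 | (R)-5-tert-butoxy-3-methyl-5-oxopentanoic acid | OC(=O)C[C@@H](C)CC(=O)OC(C)(C)C | intermediate
15 | 1-tert-butyl 5-(1,3-dioxoisoindolin-2-yl) (S)-3-methylpentanedioate | O=C(C[C@@H](C)CC(=O)OC(C)(C)C)ON1C(=O)c2ccccc2C1=O | intermediate
16 | tert-butyl (R)-4-(1,3,2-benzodioxaborol-2-yl)-3-methylbutanoate | CC(C)(C)OC(=O)C[C@H](C)CB1Oc2ccccc2O1 | intermediate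
17 | tert-butyl (R)-3-methyl-4-(4,4,5,5-tetramethyl-1,3,2-dioxaborolan-2-yl)butanoate | CC1(C)OB(C[C@@H](C)CC(=O)OC(C)(C)C)OC1(C)C | intermediate
18 | (R)-1-{5-[2,5-bis(tert-butyldimethylsilyloxy)phenyl]furan-3-yl}-1-lithio-4-methylpent-3-en-1-yl N,N-diisopropylcarbamate (Li in the place of the carbinol H of 10) | CC(C)N(C(C)C)C(=O)O[C@]([Li])(CC=C(C)C)c1coc(-c2cc(O[Si](C)(C)C(C)(C)C)ccc2O[Si](C)(C)C(C)(C)C)c1 | intermediate
19 | lithium boronate complex of 18 with 17 (boron in the place of lithium; four-coordinate boron bearing C4, the carbamate-bearing C5 and the pinacolate) | [Li+].CC(C)N(C(C)C)C(=O)O[C@]([B-]3(C[C@@H](C)CC(=O)OC(C)(C)C)OC(C)(C)C(C)(C)O3)(CC=C(C)C)c1coc(-c2cc(O[Si](C)(C)C(C)(C)C)ccc2O[Si](C)(C)C(C)(C)C)c1 | intermediate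
20 | tert-butyl (3R,5S)-5-{5-[2,5-bis(tert-butyldimethylsilyloxy)phenyl]furan-3-yl}-3,8-dimethyl-5-(4,4,5,5-tetramethyl-1,3,2-dioxaborolan-2-yl)non-7-enoate | CC(C)=CC[C@](B1OC(C)(C)C(C)(C)O1)(C[C@@H](C)CC(=O)OC(C)(C)C)c1coc(-c2cc(O[Si](C)(C)C(C)(C)C)ccc2O[Si](C)(C)C(C)(C)C)c1 | intermediate
21 | tert-butyl (3R,5S)-5-[5-(2,5-dihydroxyphenyl)furan-3-yl]-3,8-dimethylnon-7-enoate | CC(C)=CC[C@H](C[C@@H](C)CC(=O)OC(C)(C)C)c1coc(-c2cc(O)ccc2O)c1 | intermediate
22 | trimethylsilyl (3R,5S)-5-{5-[2,5-bis(trimethylsilyloxy)phenyl]furan-3-yl}-3,8-dimethylnon-7-enoate | CC(C)=CC[C@H](C[C@@H](C)CC(=O)O[Si](C)(C)C)c1coc(-c2cc(O[Si](C)(C)C)ccc2O[Si](C)(C)C)c1 | intermediate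
23 | (3R,5S)-5-[5-(2,5-dihydroxyphenyl)furan-3-yl]-3,8-dimethylnon-7-enoic acid | CC(C)=CC[C@H](C[C@@H](C)CC(=O)O)c1coc(-c2cc(O)ccc2O)c1 | target

**Step count.** Total: 13 steps. Longest linear sequence: 8 steps (steps 6–10, then 11–13; fragment A, steps 1–5 then 11–13, is equally long).

**Steps most likely to fail, with fallbacks**

1. Step 11 (key step). The organolithium may be lost before boron captures it, either by metalation of furan C2–H in place of the furylic C–H or by proton transfer from, or addition to, the ester. Boronate 19 may also revert to its components before the shift, so that conversion and configurational purity at C5 fall. The fallback sets out from 15, uses 10 unchanged and returns at 21; it stays within the same reaction family, because no shorter route of established chemistry to this C5 centre was found. The photoborylation of 15 would be quenched with neopentyl glycol in place of pinacol, which gives tert-butyl (R)-4-(5,5-dimethyl-1,3,2-dioxaborinan-2-yl)-3-methylbutanoate F1. This unhindered six-membered boronic ester is the established remedy for slow or reversible capture of lithiated secondary benzylic carbamates: it takes up the carbanion faster, which leaves less time for reaction at the ester, and its boronates do not dissociate. The union can then be run in two separate stages, boronate formation at −78 °C and the 1,2-shift on heating in Et2O/CHCl3 without additive. The product, tert-butyl (3R,5S)-5-{5-[2,5-bis(tert-butyldimethylsilyloxy)phenyl]furan-3-yl}-5-(5,5-dimethyl-1,3,2-dioxaborinan-2-yl)-3,8-dimethylnon-7-enoate F2, would be treated with Bu4NF·3H2O as in step 12 to give 21.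

2. Step 12. Silicon consumes fluoride first and sets phenoxides free, so the C–B protonolysis at C5 may become slow or lose its retentive course because phenol protons compete with boron-bound water, and the unmasked hydroquinone may be oxidised under the basic conditions. The fallback sets out from 20 and returns at 23, and it separates the two events. Cs2CO3 in wet DMF at rt under argon, which cleaves aryl silyl ethers but not a hindered tertiary boronic ester or a tert-butyl ester, would give tert-butyl (3R,5S)-5-[5-(2,5-dihydroxyphenyl)furan-3-yl]-3,8-dimethyl-5-(4,4,5,5-tetramethyl-1,3,2-dioxaborolan-2-yl)non-7-enoate F3. Chloromethyl methyl ether and iPr2NEt in CH2Cl2 would then give the fluoride-stable bis(methoxymethyl) ether tert-butyl (3R,5S)-5-{5-[2,5-bis(methoxymethoxy)phenyl]furan-3-yl}-3,8-dimethyl-5-(4,4,5,5-tetramethyl-1,3,2-dioxaborolan-2-yl)non-7-enoate F4. Protodeboronation with Bu4NF·3H2O, now on a substrate that releases no phenoxide, would give tert-butyl (3R,5S)-5-{5-[2,5-bis(methoxymethoxy)phenyl]furan-3-yl}-3,8-dimethylnon-7-enoate F5. TMSOTf with 2,2′-bipyridyl and 2,6-lutidine in CH2Cl2, followed by water, removes aryl methoxymethyl ethers and the tert-butyl ester together under non-protic conditions and would give 23.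

3. Step 2. Protodeboronation of the 2-furylboronic acid may outrun transmetalation with the hindered, electron-rich aryl bromide, or the aqueous base may cleave the aryl silyl ethers. The fallback sets out from 2 and returns at 4, and it reverses the polarity of the coupling so that the boron sits on the stable partner. Miyaura borylation of 2 (bis(pinacolato)diboron, Pd(dppf)Cl2, KOAc, dioxane, 90 °C) would give 2-[2,5-bis(tert-butyldimethylsilyloxy)phenyl]-4,4,5,5-tetramethyl-1,3,2-dioxaborolane F6. Suzuki–Miyaura coupling of F6 with methyl 5-bromofuran-3-carboxylate (COC(=O)c1coc(Br)c1, a catalogue compound or the methyl ester of 5-bromofuran-3-carboxylic acid; Pd(dppf)Cl2, K3PO4, dioxane/H2O, 60 °C), in which the electron-poor bromofuran adds quickly to palladium, would give methyl 5-[2,5-bis(tert-butyldimethylsilyloxy)phenyl]furan-3-carboxylate F7. Reduction with iBu2AlH in CH2Cl2 at −78 °C would give {5-[2,5-bis(tert-butyldimethylsilyloxy)phenyl]furan-3-yl}methanol F8, and MnO2 in CH2Cl2 would oxidise this furylic alcohol to aldehyde 4.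

**Further compounds**

F1 | step 11 | tert-butyl (R)-4-(5,5-dimethyl-1,3,2-dioxaborinan-2-yl)-3-methylbutanoate | CC1(C)COB(C[C@@H](C)CC(=O)OC(C)(C)C)OC1
F2 | step 11 | tert-butyl (3R,5S)-5-{5-[2,5-bis(tert-butyldimethylsilyloxy)phenyl]furan-3-yl}-5-(5,5-dimethyl-1,3,2-dioxaborinan-2-yl)-3,8-dimethylnon-7-enoate | CC(C)=CC[C@](B1OCC(C)(C)CO1)(C[C@@H](C)CC(=O)OC(C)(C)C)c1coc(-c2cc(O[Si](C)(C)C(C)(C)C)ccc2O[Si](C)(C)C(C)(C)C)c1
F3 | step 12 | tert-butyl (3R,5S)-5-[5-(2,5-dihydroxyphenyl)furan-3-yl]-3,8-dimethyl-5-(4,4,5,5-tetramethyl-1,3,2-dioxaborolan-2-yl)non-7-enoate | CC(C)=CC[C@](B1OC(C)(C)C(C)(C)O1)(C[C@@H](C)CC(=O)OC(C)(C)C)c1coc(-c2cc(O)ccc2O)c1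
F4 | step 12 | tert-butyl (3R,5S)-5-{5-[2,5-bis(methoxymethoxy)phenyl]furan-3-yl}-3,8-dimethyl-5-(4,4,5,5-tetramethyl-1,3,2-dioxaborolan-2-yl)non-7-enoate | CC(C)=CC[C@](B1OC(C)(C)C(C)(C)O1)(C[C@@H](C)CC(=O)OC(C)(C)C)c1coc(-c2cc(OCOC)ccc2OCOC)c1
F5 | step 12 | tert-butyl (3R,5S)-5-{5-[2,5-bis(methoxymethoxy)phenyl]furan-3-yl}-3,8-dimethylnon-7-enoate | CC(C)=CC[C@H](C[C@@H](C)CC(=O)OC(C)(C)C)c1coc(-c2cc(OCOC)ccc2OCOC)c1
F6 | step 2 | 2-[2,5-bis(tert-butyldimethylsilyloxy)phenyl]-4,4,5,5-tetramethyl-1,3,2-dioxaborolane | CC(C)(C)[Si](C)(C)Oc1ccc(O[Si](C)(C)C(C)(C)C)c(B2OC(C)(C)C(C)(C)O2)c1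
F7 | step 2 | methyl 5-[2,5-bis(tert-butyldimethylsilyloxy)phenyl]furan-3-carboxylate | COC(=O)c1coc(-c2cc(O[Si](C)(C)C(C)(C)C)ccc2O[Si](C)(C)C(C)(C)C)c1
F8 | step 2 | {5-[2,5-bis(tert-butyldimethylsilyloxy)phenyl]furan-3-yl}methanol | OCc1coc(-c2cc(O[Si](C)(C)C(C)(C)C)ccc2O[Si](C)(C)C(C)(C)C)c1
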